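## Retrosynthetic overview

1. The target comes from the tricyclic C8 alcohol by C8–O methacrylation and C9–O desilylation.
2. Key disconnection C7–C8: a C8 aldehyde and a 3-(bromomethyl)butenolide. CrCl2 turns the lactone β-carbon C7 into a nucleophile (a lactone homoenolate, d3 equivalent), which closes the ten-membered carbocycle last, sets C7 and C8 and regenerates the α-methylene lactone.
3. The butenolide comes from C6–O acylation with 2-(bromomethyl)acrylic acid and ring-closing metathesis; the aldehyde comes from a primary silyl ether.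
4. The furanone comes from a lithium acetylide and an α-hydroxy-γ-lactone, via an α'-hydroxy ynone that closes to the 3(2H)-furanone (C4–O–C1).
5. Fragments: a lactone (C3–C7; C4 by a copper bis(oxazoline) pyruvate aldol, C6 by CBS reduction) and an alkyne (C8–C10 and C1–C2; Sharpless epoxidation, alkynylalane opening). Ring order: furanone, then butenolide, then ten-membered ring.

Assumption: germacrane-type numbering is used for the skeleton. C1 = furanone carbon carrying the side chain, C2 = furanone CH, C3 = ketone, C4 = quaternary C–O carbon with its methyl, C5 = CH2, C6 = lactone CH–O, C7 = lactone CH, C8 = CH–O-methacrylate, C9 = CH–OH, C10 = CH–CH3, C11/C13 = exocyclic alkene, C12 = lactone C=O. The target is (4R,6S,7R,8S,9S,10S).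

## Route

Step 1
Reactants: 1 (E)-4-phenylbut-3-en-2-one
Product: 2 (E)-trimethyl[(4-phenylbuta-1,3-dien-2-yl)oxy]silane
Conditions: TMSOTf, Et3N, CH2Cl2, 0 °C
Reagents that add atoms: trimethylsilyl trifluoromethanesulfonate, C[Si](C)(C)OS(=O)(=O)C(F)(F)F
Why: Soft enolisation (silyl enol ether formation) can only occur at the methyl group of the enone, giving the 2-silyloxydiene with the (E)-styryl unit intact; no stereocentre is formed.

Step 2
Reactants: 2 (E)-trimethyl[(4-phenylbuta-1,3-dien-2-yl)oxy]silane; 3 methyl pyruvate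
Product: 5 methyl (2R,5E)-2-hydroxy-2-methyl-4-oxo-6-phenylhex-5-enoate, via silyl ether 4 (not isolated)
Conditions: [Cu((R,R)-tBu-box)](OTf)2 (10 mol %), THF, −78 °C; then 1 M HCl, THF, 0 °C
Reagents that add atoms: none
Why: Catalytic enantioselective Mukaiyama aldol addition to a pyruvate ester (Evans bis(oxazoline)–Cu(OTf)2 system): the pyruvate chelates copper through both carbonyls, the tert-butyl groups of the (R,R)-ligand leave the re face of the ketone open to the terminal CH2 of the enol silane, so the quaternary carbinol carbon C4 is formed as R, and the transferred silyl group is hydrolysed on work-up.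

Step 3
Reactants: 5 methyl (2R,5E)-2-hydroxy-2-methyl-4-oxo-6-phenylhex-5-enoate
Product: 7 (3R,5S)-3-hydroxy-3-methyl-5-[(E)-2-phenylethenyl]oxolan-2-one, via diol ester 6 (not isolated)
Conditions: (R)-2-methyl-CBS-oxazaborolidine (20 mol %), catecholborane, toluene, −78 °C; MeOH; then 1 M HCl/THF, rt
Reagents that add atoms: none
Why: Corey–Bakshi–Shibata reduction with the (R)-oxazaborolidine treats the styryl group as the large substituent and gives the (S)-allylic alcohol at C6 under reagent control (1,2-reduction only), after which the γ-hydroxy ester lactonises on acidic work-up to a five-membered lactone from which the minor C6 epimer is separable.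

Step 4
Reactants: 8 (E)-but-2-en-1-ol
Product: 9 [(2R,3R)-3-methyloxiran-2-yl]methanol
Conditions: Ti(OiPr)4 (10 mol %), D-(−)-diethyl tartrate (12 mol %), t-BuOOH, 4 Å sieves, CH2Cl2, −20 °C
Reagents that add atoms: tert-butyl hydroperoxide, CC(C)(C)OO
Why: Katsuki–Sharpless asymmetric epoxidation of the (E)-allylic alcohol with the D-(−)-tartrate catalyst delivers oxygen to one face to give the (2R,3R)-epoxy alcohol, which fixes C9 and the configuration from which C10 is derived.

Step 5
Reactants: 9 [(2R,3R)-3-methyloxiran-2-yl]methanol; 10 ethynyltrimethylsilane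
Product: 13 (2S,3R)-3-methylpent-4-yne-1,2-diol, via alkynylalane 11 (not isolated), via silylalkyne diol 12 (not isolated)
Conditions: 10, n-BuLi, toluene, −78 °C; Et2AlCl, −78 → 0 °C; then 9, 0 °C → rt; then MeOH, K2CO3, rt
Reagents that add atoms: none
Why: Alkynylalanes open trans-2,3-epoxy alcohols regioselectively at C3, distal to the aluminium-bound CH2O group, by SN2 attack with inversion, which converts the trans-epoxide into the C9-hydroxy/C10-methyl syn pair (C9 S and C10 S in the target), and K2CO3/MeOH then removes the C-silyl group.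

Step 6
Reactants: 13 (2S,3R)-3-methylpent-4-yne-1,2-diol
Product: 14 (2S,3R)-3-methyl-1,2-bis(triethylsilyloxy)pent-4-yne
Conditions: Et3SiCl, imidazole, DMF, 0 °C → rt
Reagents that add atoms: chlorotriethylsilane, CC[Si](CC)(CC)Cl
Why: Standard silylation of both hydroxyl groups; the primary triethylsilyl ether is the latent C8 aldehyde and the secondary one protects the C9 oxygen to the end.

Step 7
Reactants: 14 (2S,3R)-3-methyl-1,2-bis(triethylsilyloxy)pent-4-yne; 7 (3R,5S)-3-hydroxy-3-methyl-5-[(E)-2-phenylethenyl]oxolan-2-one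
Product: 16 (2R)-5-[(2S,3S)-3,4-bis(triethylsilyloxy)butan-2-yl]-2-[(2S,3E)-2-hydroxy-4-phenylbut-3-en-1-yl]-2-methylfuran-3(2H)-one, via hydroxy ynone 15 (not isolated)
Conditions: 14, n-BuLi, THF, −78 °C; add 7 pre-treated with LiN(SiMe3)2 (1.0 equiv), THF, −78 → −40 °C; then AcOH, Et2NH, EtOH, −78 °C → rt
Reagents that add atoms: none
Why: Acyl substitution at the non-enolisable lactone carbonyl (its α-carbon is quaternary) stops at the lithium lactolate so that only one acetylide adds, and the α'-hydroxy ynone released on quenching undergoes amine-mediated conjugate addition and 5-endo ring closure of the tertiary C4 hydroxyl onto C1 to give the 3(2H)-furanone, freeing the C6 hydroxyl without touching any stereocentre.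

Step 8
Reactants: 16 (furanone alcohol from step 7); 17 2-(bromomethyl)prop-2-enoic acid
Product: 19 (1E,3S)-4-{(2R)-5-[(2S,3S)-3,4-bis(triethylsilyloxy)butan-2-yl]-2-methyl-3-oxo-2,3-dihydrofuran-2-yl}-1-phenylbut-1-en-3-yl 2-(bromomethyl)prop-2-enoate, via acid chloride 18 (not isolated)
Conditions: 17, (COCl)2, cat. DMF, CH2Cl2, 0 °C → rt; then 16, 2,6-lutidine, CH2Cl2, −20 → 0 °C
Reagents that add atoms: none
Why: Acylation of the secondary allylic C6 alcohol with the acid chloride made in situ, using the hindered base 2,6-lutidine because nucleophilic amines would displace the allylic bromide; no stereocentre is affected.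

Step 9
Reactants: 19 (bromomethylacrylate ester from step 8)
Product: 20 (2R)-5-[(2S,3S)-3,4-bis(triethylsilyloxy)butan-2-yl]-2-{[(2S)-4-(bromomethyl)-5-oxo-2,5-dihydrofuran-2-yl]methyl}-2-methylfuran-3(2H)-one
Conditions: second-generation Hoveyda–Grubbs catalyst (H2IMes)Cl2Ru(=CH-C6H4-2-OiPr) (10 mol %), toluene (5 mM), 80 °C
Reagents that add atoms: none
Why: Ring-closing metathesis of an allylic 2-substituted acrylate to an α-substituted butenolide, initiated at the styryl alkene; the phosphine-free catalyst avoids quaternisation by the allylic bromide and the C6 stereocentre is untouched.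

Step 10
Reactants: 20 (bromomethylbutenolide from step 9)
Product: 21 (2S,3S)-3-[(5R)-5-{[(2S)-4-(bromomethyl)-5-oxo-2,5-dihydrofuran-2-yl]methyl}-5-methyl-4-oxo-4,5-dihydrofuran-2-yl]-2-(triethylsilyloxy)butanal
Conditions: (COCl)2, DMSO, CH2Cl2, −78 → −35 °C; then iPr2NEt, −78 → −40 °C; pH 7 buffer
Reagents that add atoms: none
Why: Swern conditions oxidise a primary triethylsilyl ether directly to the aldehyde (chloride-assisted silyl loss from the alkoxysulfonium ion) while the secondary triethylsilyl ether survives, and the hindered base at low temperature avoids epimerisation at C9 and substitution or elimination of the allylic bromide.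

Step 11
Reactants: 21 (bromo aldehyde from step 10)
Product: 22 tricyclic C8 alcohol: the target without its methacryloyl group and with a triethylsilyl ether on the C9 oxygen (configuration at C4, C6, C7, C8, C9 and C10 as in the target)
Conditions: CrCl2 (10 equiv), THF, slow addition to 2 mM, rt
Reagents that add atoms: none
Why: Proposed new method: CrCl2 inserts into the allylic C–Br bond to give an allylchromium species bound at the exocyclic CH2, which adds to the tethered aldehyde through the lactone β-carbon C7 with allylic transposition (a normally electrophilic a3 carbon made nucleophilic, so two electrophilic carbons are joined), re-forming the α-methylene lactone and closing the ten-membered ring; attack anti to the C5 substituent of the butenolide gives the 6,7-trans lactone (C7 S) and the chair-like six-membered transition state of the geometrically fixed (E)-type allylmetal with the aldehyde substituent pseudo-equatorial gives the 7,8-anti alcohol (C8 S), whereas the Felkin preference of the α-silyloxy centre is mismatched and is the main uncertainty; the closest known reactions are intermolecular CrCl2-mediated allylations of aldehydes with 3-(bromomethyl)furan-2(5H)-ones and intramolecular Nozaki–Hiyama–Kishi (Barbier-type) allylations that close the ten-membered ring of germacranolides.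

Step 12
Reactants: 22 (tricyclic C8 alcohol)
Product: 23 9-O-triethylsilyl ether of the target
Conditions: methacrylic anhydride, Et3N, DMAP (cat.), CH2Cl2, 0 °C → rt
Reagents that add atoms: methacrylic anhydride, C=C(C)C(=O)OC(=O)C(C)=C
Why: DMAP-catalysed acylation of the only free hydroxyl (C8) with methacrylic anhydride, with retention at C8.

Step 13
Reactants: 23 (9-O-triethylsilyl ether of the target)
Product: 24 CNP0195404.1, (4R,6S,7R,8S,9S,10S)-9-hydroxy-8-methacryloyloxy-3-oxo-1,4-epoxygermacra-1,11(13)-dien-12,6-olide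
Conditions: HF·pyridine, THF/pyridine, 0 °C
Reagents that add atoms: none
Why: Acidic fluoride cleavage of the secondary triethylsilyl ether leaves the two enoate esters, the furanone and the α-methylene lactone intact and avoids base-induced 8→9 acyl migration.

## Compound list

1 | (E)-4-phenylbut-3-en-2-one | CC(=O)/C=C/c1ccccc1 | starting material
2 | (E)-trimethyl[(4-phenylbuta-1,3-dien-2-yl)oxy]silane | C=C(O[Si](C)(C)C)/C=C/c1ccccc1 | intermediate
3 | methyl pyruvate | COC(=O)C(C)=O | starting material
4 | methyl (2R,5E)-2-methyl-4-oxo-6-phenyl-2-(trimethylsilyloxy)hex-5-enoate; not isolated | COC(=O)[C@](C)(O[Si](C)(C)C)CC(=O)/C=C/c1ccccc1 | intermediate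
5 | methyl (2R,5E)-2-hydroxy-2-methyl-4-oxo-6-phenylhex-5-enoate | COC(=O)[C@](C)(O)CC(=O)/C=C/c1ccccc1 | intermediate
6 | methyl (2R,4S,5E)-2,4-dihydroxy-2-methyl-6-phenylhex-5-enoate; not isolated | COC(=O)[C@](C)(O)C[C@H](O)/C=C/c1ccccc1 | intermediate
7 | (3R,5S)-3-hydroxy-3-methyl-5-[(E)-2-phenylethenyl]oxolan-2-one | C[C@@]1(O)C[C@@H](/C=C/c2ccccc2)OC1=O | intermediate
8 | (E)-but-2-en-1-ol | C/C=C/CO | starting material
9 | [(2R,3R)-3-methyloxiran-2-yl]methanol | OC[C@H]1O[C@@H]1C | intermediate
10 | ethynyltrimethylsilane | C#C[Si](C)(C)C | starting material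
11 | diethyl[(trimethylsilyl)ethynyl]alane; not isolated | CC[Al](CC)C#C[Si](C)(C)C | intermediate
12 | (2S,3R)-3-methyl-5-(trimethylsilyl)pent-4-yne-1,2-diol; not isolated | OC[C@@H](O)[C@H](C)C#C[Si](C)(C)C | intermediate
13 | (2S,3R)-3-methylpent-4-yne-1,2-diol | OC[C@@H](O)[C@H](C)C#C | intermediate
14 | (2S,3R)-3-methyl-1,2-bis(triethylsilyloxy)pent-4-yne | CC[Si](CC)(CC)OC[C@@H](O[Si](CC)(CC)CC)[C@H](C)C#C | intermediate
15 | (1E,3S,5R,9R,10S)-3,5-dihydroxy-5,9-dimethyl-1-phenyl-10,11-bis(triethylsilyloxy)undec-1-en-7-yn-6-one; not isolated | CC[Si](CC)(CC)OC[C@@H](O[Si](CC)(CC)CC)[C@H](C)C#CC(=O)[C@](C)(O)C[C@H](O)/C=C/c1ccccc1 | intermediate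
16 | (2R)-5-[(2S,3S)-3,4-bis(triethylsilyloxy)butan-2-yl]-2-[(2S,3E)-2-hydroxy-4-phenylbut-3-en-1-yl]-2-methylfuran-3(2H)-one | CC[Si](CC)(CC)OC[C@@H](O[Si](CC)(CC)CC)[C@H](C)C1=CC(=O)[C@@](C)(C[C@H](O)/C=C/c2ccccc2)O1 | intermediate
17 | 2-(bromomethyl)prop-2-enoic acid | C=C(CBr)C(=O)O | starting material
18 | 2-(bromomethyl)prop-2-enoyl chloride; not isolated | C=C(CBr)C(=O)Cl | intermediate
19 | (1E,3S)-4-{(2R)-5-[(2S,3S)-3,4-bis(triethylsilyloxy)butan-2-yl]-2-methyl-3-oxo-2,3-dihydrofuran-2-yl}-1-phenylbut-1-en-3-yl 2-(bromomethyl)prop-2-enoate | CC[Si](CC)(CC)OC[C@@H](O[Si](CC)(CC)CC)[C@H](C)C1=CC(=O)[C@@](C)(C[C@H](OC(=O)C(=C)CBr)/C=C/c2ccccc2)O1 | intermediate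
20 | (2R)-5-[(2S,3S)-3,4-bis(triethylsilyloxy)butan-2-yl]-2-{[(2S)-4-(bromomethyl)-5-oxo-2,5-dihydrofuran-2-yl]methyl}-2-methylfuran-3(2H)-one | CC[Si](CC)(CC)OC[C@@H](O[Si](CC)(CC)CC)[C@H](C)C1=CC(=O)[C@@](C)(C[C@@H]2OC(=O)C(CBr)=C2)O1 | intermediate
21 | (2S,3S)-3-[(5R)-5-{[(2S)-4-(bromomethyl)-5-oxo-2,5-dihydrofuran-2-yl]methyl}-5-methyl-4-oxo-4,5-dihydrofuran-2-yl]-2-(triethylsilyloxy)butanal | O=C[C@@H](O[Si](CC)(CC)CC)[C@H](C)C1=CC(=O)[C@@](C)(C[C@@H]2OC(=O)C(CBr)=C2)O1 | intermediate
22 | tricyclic C8 alcohol: target without the methacryloyl group, C9–O-triethylsilyl, stereocentres as in the target | O[C@@H]1[C@@H](O[Si](CC)(CC)CC)[C@H](C)C2=CC(=O)[C@@](C)(C[C@@H]3OC(=O)C(=C)[C@@H]13)O2 | intermediate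
23 | 9-O-triethylsilyl ether of the target | C=C(C)C(=O)O[C@@H]1[C@@H](O[Si](CC)(CC)CC)[C@H](C)C2=CC(=O)[C@@](C)(C[C@@H]3OC(=O)C(=C)[C@@H]13)O2 | intermediate
24 | CNP0195404.1, (4R,6S,7R,8S,9S,10S)-9-hydroxy-8-methacryloyloxy-3-oxo-1,4-epoxygermacra-1,11(13)-dien-12,6-olide | C=C(C)C(=O)O[C@@H]1[C@@H](O)[C@H](C)C2=CC(=O)[C@@](C)(C[C@@H]3OC(=O)C(=C)[C@@H]13)O2 | target

## Step count and risks

Total step count: 13.
Longest linear sequence: 10 steps (8 → 24 through steps 4–13; the branch 1 → 24 through steps 1–3 and 7–13 is equally long).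

Three steps most likely to fail:

**Step 11 (chromium ring closure).** The ten-membered ring closure may be slow, and the mismatched Felkin preference at the aldehyde may give the C8 epimer. The fallback sets out from 21 and comes back at 23. If the closure gives mainly the epimeric alcohol, the C8 epimer of 22 F1, it is not acylated as in step 12. Instead it is esterified with inversion by methacrylic acid, PPh3 and DIAD in toluene at 0 °C → rt (Mitsunobu). This gives 23 directly, so C8 is set by SN2 displacement instead of by the ring closure, and step 13 follows unchanged.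

**Step 9 (metathesis with the allylic bromide in place; this also covers the bromide's exposure to amine in step 10).** The fallback sets out from 16 and comes back at 22. The bromide is replaced by an allylic acetate that becomes the nucleophile only at the end. Alcohol 16 is esterified with 2-(acetoxymethyl)acrylic acid (DCC, cat. DMAP, CH2Cl2, 0 °C) to the acetoxymethyl acrylate F2. Ring-closing metathesis with the same catalyst gives the 3-(acetoxymethyl)butenolide F3. Swern oxidation of the primary silyl ether as in step 10 gives the acetoxy aldehyde F4. F4 is then cyclised with Pd(PPh3)4 (cat.) and InI in THF at high dilution: zerovalent palladium ionises the acetate to a π-allyl complex, reductive transmetalation gives the allylindium, and the same C7 → C8 addition gives 22.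

**Step 7 (single acetylide addition to the hydroxy lactone and one-pot furanone closure).** The fallback sets out from 7 and comes back at 15. Lactone 7 is opened with MeNH(OMe)·HCl and AlMe3 in CH2Cl2 to the Weinreb amide F5. Three equivalents of lithiated 14 are added (two are consumed by the hydroxyl groups and recovered as 14) to give hydroxy ynone 15. This is now isolated and cyclised separately to 16 with Et2NH/EtOH or with (Ph3P)AuCl/AgOTf (cat.) in toluene.

## Further compounds

F1 | step 11 | C8 epimer of 22 (8R alcohol, C9–O-triethylsilyl) | O[C@H]1[C@@H](O[Si](CC)(CC)CC)[C@H](C)C2=CC(=O)[C@@](C)(C[C@@H]3OC(=O)C(=C)[C@@H]13)O2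
F2 | step 9 | (1E,3S)-4-{(2R)-5-[(2S,3S)-3,4-bis(triethylsilyloxy)butan-2-yl]-2-methyl-3-oxo-2,3-dihydrofuran-2-yl}-1-phenylbut-1-en-3-yl 2-(acetoxymethyl)prop-2-enoate | CC[Si](CC)(CC)OC[C@@H](O[Si](CC)(CC)CC)[C@H](C)C1=CC(=O)[C@@](C)(C[C@H](OC(=O)C(=C)COC(C)=O)/C=C/c2ccccc2)O1
F3 | step 9 | (2R)-2-{[(2S)-4-(acetoxymethyl)-5-oxo-2,5-dihydrofuran-2-yl]methyl}-5-[(2S,3S)-3,4-bis(triethylsilyloxy)butan-2-yl]-2-methylfuran-3(2H)-one | CC[Si](CC)(CC)OC[C@@H](O[Si](CC)(CC)CC)[C@H](C)C1=CC(=O)[C@@](C)(C[C@@H]2OC(=O)C(COC(C)=O)=C2)O1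
F4 | step 9 | (2S,3S)-3-[(5R)-5-{[(2S)-4-(acetoxymethyl)-5-oxo-2,5-dihydrofuran-2-yl]methyl}-5-methyl-4-oxo-4,5-dihydrofuran-2-yl]-2-(triethylsilyloxy)butanal | O=C[C@@H](O[Si](CC)(CC)CC)[C@H](C)C1=CC(=O)[C@@](C)(C[C@@H]2OC(=O)C(COC(C)=O)=C2)O1
F5 | step 7 | (2R,4S,5E)-2,4-dihydroxy-N-methoxy-N,2-dimethyl-6-phenylhex-5-enamide | CON(C)C(=O)[C@](C)(O)C[C@H](O)/C=C/c1ccccc1
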